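The vessel is closed, stirred and held at one temperature, and oak and ash differ from each other in nothing but the time.

in all of them: free monomer 2.2 M
- Friday's: initiator 31 mM; run made earlier
- Sunday's: initiator 48 mM; run made earlier
- oak: initiator 22 mM; time 2.0 min
- ash: initiator 22 mM; time 0.50 min

- Friday's (time / s: monomer in chains / %, free monomer / %): 10.0: 3.5, 95.6; 15.0: 6.4, 93.6; 25.0: 12.1, 87.5; 40.0: 22.3, 75.7; 80.0: 47.1, 53.2
- Sunday's (time / s: monomer in chains / %, free monomer / %): 10.0: 4.6, 95.3; 15.0: 9.5, 91.2; 25.0: 16.8, 83.6; 40.0: 28.6, 70.7; 60.0: 44.2, 56.7; 80.0: 55.2, 44.5

(scatter of a reading: 0.5 percentage points)

- the average divides the monomer in chains by the number of chains begun, living and dead together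
- the numbers in the tables scatter with a standard deviation of 0.5 percentage points
- the earlier runs do not show the number of chains; that part of a forecast is a guess

- which of the two ends with the longer chains by the average number of monomer units in a chain (chains begun, living or dead) ("neither" if they lie within 10 %) (oak / ash / neither)
- average number of monomer units in a chain (chains begun, living or dead) at the end, oak
- average number of monomer units in a chain (chains begun, living or dead) at the end, ash

After a short lag the free monomer in Friday's and Sunday's runs falls pseudo-first-order, so the logarithm of its fall reads as a steady slope. I take the living ends to be the one concentration that sets this slope. I read it two ways, from the free monomer lost and from the monomer in chains gained. From 40.0 s to 80.0 s, Sunday's run gives 0.0116 s⁻¹ and 0.0117 s⁻¹, and these agree. Over the matching span, Friday's run gives 0.00882 s⁻¹ and 0.00961 s⁻¹, and these part. Its two columns at 40.0 s sum to 98.0 %, while a reading scatters by 0.5 percentage points, so I judge that this reading cheats. From 25.0 s to 80.0 s, Friday's columns give 0.00905 s⁻¹ and 0.00923 s⁻¹, and Friday's line runs back to a lag of 10.2 s.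

Sunday's slope is 1.28 times Friday's for 1.55 times the initiator, near the square root, 1.24. Scaling Friday's slope by that root gives 0.00762 s⁻¹, the pace, meaning the slope of the logarithmic fall of free monomer at the charge of oak and ash. Oak then has 56.7 % reacted and ash 14.0 %. The number of chains is my guess: a flat slope suggests the ends stop increasing after the lag, so I give both flasks one count. Oak's chains then end 4.05 times as long as ash's. If every initiator charged began one chain, the lengths would be 56.7 in oak and 14.0 in ash, and I take these as low estimates.

The forecast says neither, with 300 for oak and 290 for ash, on the ground that “Chains begun grow roughly linearly with time”.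

The longer chains stand in oak, with 94.2 for oak and 26.1 for ash, and at the end the living ends stand at 0.0130 M in oak and 0.0109 M in ash.

    2 initiator → spent initiator (k = 1.70 M⁻¹ s⁻¹)
    free monomer + living end → monomer in chains + living end, rate k2*[living end]*[free monomer] (k = 0.600 M⁻¹ s⁻¹)
    free monomer + initiator → living end + monomer in chains (k = 0.0220 M⁻¹ s⁻¹)

The pace leaves 43.3 % free monomer in oak, and oak holds 44.2 %. Now take ash read at 80 s: the pace puts 41.2 % in chains, and oak's length scaled by that share is 68.4. That flask gives 39.7 % and 68.1.

The runs come from a simulation from invented constants, noise included.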